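Readings and results come from a simulation for substances that don't exist, and the scatter is random.

The product was the one species I could read, so I reckoned what stood beside it by subtraction: S = s − P for the starting material and R = r − P for the coupling partner, with s and r their charges and P the product.

| flask | starting material | coupling partner | time |
|---|---|---|---|
| east | 100 mM | 200 mM |  |
| west | 60.0 mM | 160 mM |  |
| north-west | 300 mM | 200 mM |  |
| north-east | 100 mM | 300 mM |  |
| north | 100 mM | 200 mM | 13 min |

| run | time / min | [product] / mM |
|---|---|---|
| east run | 0.34 | 10.8 |
| east run | 1.0 | 27.1 |
| east run | 1.9 | 42.4 |
| east run | 3.1 | 56.9 |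
| east run | 4.4 | 65.9 |
| west run | 0.34 | 5.9 |
| west run | 1.0 | 14.2 |
| west run | 1.9 | 23.7 |
| west run | 3.1 | 32.2 |
| west run | 4.4 | 37.5 |
| north-west run | 0.34 | 23.0 |
| north-west run | 1.0 | 55.0 |
| north-west run | 1.9 | 85.1 |
| north-west run | 3.1 | 108.8 |
| north-west run | 4.4 | 124.6 |
| north-east run | 0.34 | 16.0 |
| north-east run | 1.0 | 41.0 |
| north-east run | 1.9 | 60.1 |
| north-east run | 3.1 | 76.4 |
| north-east run | 4.4 | 85.1 |

(readings scatter by 0.5 mM)

- apparent order in [starting material] of the starting rate, round the charge of the east run (the rate where two percent of its starting material have turned into product) (one fixed amount of product, the same in the runs compared)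
- apparent order in [coupling partner] of the starting rate, round the charge of the east run (the rate where two percent of its starting material have turned into product)
- product in the north run at 13 min, as a share of the starting material charged

- Overall: starting material + coupling partner -> product.
- Constant volume, constant temperature.
- What is held in complexes is read along with the free species.
- An order is taken over about fifteen percent of the charge, up and down.

My decision was whether a new flask, the north run, should change the east charge or keep it and stand longer. As the zero of the scale I took the plain bimolecular case, rate = κSR, in which κ stays the same from reading to reading and from charge to charge. Integrated, that case gives κ = ln(Rs/(Sr))/((r − s)t), so any drift in κ is a departure from it.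

At 1.0 min the east run gave 1.70 L mol⁻¹ min⁻¹ for this running second-order constant. At that time the north-west run gave 1.19 L mol⁻¹ min⁻¹ and the north-east run 1.90 L mol⁻¹ min⁻¹.

An order is one plus the slope of ln κ against the logarithm of the charge. These readings therefore put the order in starting material near 0.673 and in coupling partner near 1.27, both loose with the scatter and taken across wide spans. More starting material paid less than in proportion, so I kept the east charge, where the starting material, at 100 mM against 200 mM of coupling partner, is the limiting reagent by charge, and gave the north run 13 min.

In the east run κ sank from 1.64 L mol⁻¹ min⁻¹ at 3.1 min to 1.54 L mol⁻¹ min⁻¹ at 4.4 min, while κt grew at 1.30 L mol⁻¹ min⁻¹. Letting κt grow on at that pace gave a mean κ of 1.38 L mol⁻¹ min⁻¹ at 13 min, and so 91.0% product.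

The forecast, made from the same runs, gave 0.8 and 1 for the orders in starting material and coupling partner and 89.5% for the north run, and spoke of “mild saturation”.

The north run gave 86.3% product, as a share of the starting material charged, and the starting orders came to 0.77 in starting material and 1.1 in coupling partner.

    2 coupling partner ⇌ reagent dimer, settled at all times (39.90 L mol⁻¹)
    starting material + reagent dimer → product + coupling partner (6.480 L mol⁻¹ min⁻¹)
    coupling partner → lost reagent (0.2436 min⁻¹)
    2 starting material ⇌ idle substrate dimer, settled at all times (3.600 L mol⁻¹)

The loss of coupling partner to lost reagent moves the readings by 8.7 (root mean square, in units of the scatter). The north result stands 4.7 percentage points below my figure. Put into the same formula, it gives κ = 1.10 L mol⁻¹ min⁻¹ over the 13 min, less than the 1.38 L mol⁻¹ min⁻¹ I carried and less than the 1.70 L mol⁻¹ min⁻¹ that the east run, of the same charge, gave at 1.0 min. In the north-east run, product reached half of the starting material charged at 1.39 min, which gives κ = 1.83 L mol⁻¹ min⁻¹.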